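**Assumption:** locants C1–C12 refer to one monomer unit (C1 lactone carbonyl, C2 the carbon on sulfur, C4 ketone, C5 carbinol, C11 the CH(CH3)–O carbon). Both halves of the target are (2S,5S,11R), and compounds 1, 2 and 5 are bought.

## Retrosynthetic overview

1. C2–S–C2′: double sulfa-Michael addition of sulfide to two molecules of enone lactone 16 (last step, joins the two rings).
2. O11–C1: macrolactonisation of the unprotected dihydroxy (E)-4-oxo-2-enoic acid 14; this is the only ring-forming step (12-membered ring, made once, used twice).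
3. C1–C4: one-flask oxidative dearomatisation of 2-substituted furan 10, the furan being the masked (E)-4-oxo-2-enoic acid; both silyl ethers are shed in the same flask.
4. C5 by Noyori transfer hydrogenation of furyl ketone 8; C5–C6 from furan-2-carbonitrile (made industrially from furfural) and an alkoxide-masked Grignard reagent; C11 from (R)-propylene oxide.

## Route

**Step 1**
Reactants: 1 1-bromo-4-chlorobutane; 2 (R)-2-methyloxirane
Product: 4 (R)-7-chloroheptan-2-ol, via 4-chlorobutylmagnesium bromide 3 (not isolated)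
Conditions: Mg, THF, 0–20 °C; then CuI (5 mol%), 2, THF, −30 → 0 °C; 1 M HCl work-up
Reagents that add atoms: none
Why: Mg inserts selectively into C–Br, and the copper-catalysed Grignard–epoxide coupling is an SN2 opening at the unsubstituted epoxide carbon, so the C–O stereocentre of 2 is untouched and becomes C11 (R).

**Step 2**
Reactants: 4 (R)-7-chloroheptan-2-ol; 5 furan-2-carbonitrile
Product: 8 (R)-1-(furan-2-yl)-7-hydroxyoctan-1-one, via alkoxide Grignard reagent 6 (not isolated), via N-magnesio ketimine 7 (not isolated)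
Conditions: i-PrMgCl (1.0 equiv), THF, −20 °C; Mg turnings, reflux; then 5, CuBr (2 mol%), 0 → 50 °C; then 1 M HCl, 0 °C → rt
Reagents that add atoms: water, O
Why: A Normant-type alkoxide-masked Grignard reagent (deprotonation, then Mg insertion into the primary C–Cl) adds once to the nitrile to give a ketimine salt that cannot over-add and is hydrolysed to the 2-acylfuran on acid work-up (Grignard addition to a nitrile), with no protecting group needed.

**Step 3**
Reactants: 8 (R)-1-(furan-2-yl)-7-hydroxyoctan-1-one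
Product: 9 (1S,7R)-1-(furan-2-yl)octane-1,7-diol
Conditions: RuCl[(S,S)-TsDPEN](p-cymene) (1 mol%), HCO2H/Et3N 5:2, EtOAc, rt
Reagents that add atoms: none
Why: Noyori asymmetric transfer hydrogenation; the (S,S) catalyst reduces (hetero)aryl alkyl ketones to the (S)-carbinol (as acetophenone gives (S)-1-phenylethanol), which sets C5 as S (2-acylfurans typically give >95% ee) without touching the remote C11 carbinol.

**Step 4**
Reactants: 9 (1S,7R)-1-(furan-2-yl)octane-1,7-diol
Product: 10 (1S,7R)-1-(furan-2-yl)-1,7-bis(triethylsilyloxy)octane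
Conditions: TESCl (2.4 equiv), imidazole (3 equiv), DMAP (5 mol%), CH2Cl2, 0 °C → rt
Reagents that add atoms: chlorotriethylsilane (TESCl), CC[Si](Cl)(CC)CC
Why: Routine silylation of both secondary alcohols; the C5 silyl ether prevents Achmatowicz ring closure during furan opening, and TES is chosen because it falls off in the acidic finish of step 5.

**Step 5 (key step)**
Reactants: 10 (1S,7R)-1-(furan-2-yl)-1,7-bis(triethylsilyloxy)octane
Product: 14 (2E,5S,11R)-5,11-dihydroxy-4-oxododec-2-enoic acid, via Z-enal 11 (not isolated), via E-enal 12 (not isolated), via bis-TES enoic acid 13 (not isolated)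
Conditions: NBS (1.1 equiv), NaHCO3 (2 equiv), acetone/H2O 10:1, −20 °C; pyridine (2 equiv), rt; then t-BuOH, 2-methyl-2-butene, NaClO2, NaH2PO4, 0 °C → rt; then 1 M HCl, THF, rt
Reagents that add atoms: water, O; sodium chlorite, [Na+].[O-]Cl=O
Why: Oxidative furan ring-opening (NBS bromination/hydration) turns the four furan carbons into C1–C4 as the Z-4-oxo-2-enal, pyridine isomerises it to the E-enal by reversible conjugate addition, Pinnick oxidation gives the acid and dilute HCl hydrolyses both TES ethers; no stereocentre is touched, and the freed C5–OH cannot lactonise onto C1 because that would need an E-alkene in a six-membered ring.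

**Step 6**
Reactants: 14 (2E,5S,11R)-5,11-dihydroxy-4-oxododec-2-enoic acid
Product: 16 (3E,6S,12R)-6-hydroxy-12-methyl-1-oxacyclododec-3-ene-2,5-dione, via mixed anhydride 15 (not isolated)
Conditions: MNBA (2-methyl-6-nitrobenzoic anhydride, 1.3 equiv), DMAP (3 equiv), CH2Cl2 (1 mM final), rt, syringe-pump addition of 14 in THF over 12 h
Reagents that add atoms: none
Why: Shiina macrolactonisation; O11 attacks the mixed anhydride under high dilution to close the 12-membered ring with retention at C11, while the α′-ketol OH at C5 is the poorer nucleophile and its only intramolecular lactone is geometrically forbidden by the E-alkene.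

**Step 7**
Reactants: 16 (3E,6S,12R)-6-hydroxy-12-methyl-1-oxacyclododec-3-ene-2,5-dione (two molecules)
Product: 18 thiocladospolide F, via thiol 17 (not isolated)
Conditions: Na2S·9H2O (0.50 equiv), NaH2PO4/Na2HPO4 buffer pH 7.5–MeCN 1:1 (degassed), 0 °C → rt
Reagents that add atoms: sodium sulfide nonahydrate, O.O.O.O.O.O.O.O.O.[Na+].[Na+].[S-2]
Why: Double sulfa-Michael addition; hydrosulfide attacks C2 (β to the ketone, the stronger activating group) to give thiol 17, whose thiolate adds in the same way to a second enone; both C2 centres are set by the macrocycle (attack on the exposed face, reversible by retro-Michael so the favoured diastereomer accumulates) and are expected, but not proven, to be 2S as in the natural product.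

## Compound list

1 | 1-bromo-4-chlorobutane | ClCCCCBr | starting material
2 | (R)-2-methyloxirane ((R)-propylene oxide) | C[C@@H]1CO1 | starting material
3 | 4-chlorobutylmagnesium bromide | ClCCCC[Mg]Br | intermediate
4 | (R)-7-chloroheptan-2-ol | C[C@@H](O)CCCCCCl | intermediate
5 | furan-2-carbonitrile | N#Cc1ccco1 | starting material
6 | chloromagnesium (R)-7-(chloromagnesio)heptan-2-olate (alkoxide Grignard reagent) | C[C@@H](O[Mg]Cl)CCCCC[Mg]Cl | intermediate
7 | N,O-bis(chloromagnesium) salt of (R)-1-(furan-2-yl)-7-hydroxyoctan-1-imine | C[C@@H](O[Mg]Cl)CCCCCC(=N[Mg]Cl)c1ccco1 | intermediate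
8 | (R)-1-(furan-2-yl)-7-hydroxyoctan-1-one | C[C@@H](O)CCCCCC(=O)c1ccco1 | intermediate
9 | (1S,7R)-1-(furan-2-yl)octane-1,7-diol | C[C@@H](O)CCCCC[C@H](O)c1ccco1 | intermediate
10 | (1S,7R)-1-(furan-2-yl)-1,7-bis(triethylsilyloxy)octane | C[C@@H](O[Si](CC)(CC)CC)CCCCC[C@H](O[Si](CC)(CC)CC)c1ccco1 | intermediate
11 | (2Z,5S,11R)-4-oxo-5,11-bis(triethylsilyloxy)dodec-2-enal | C[C@@H](O[Si](CC)(CC)CC)CCCCC[C@H](O[Si](CC)(CC)CC)C(=O)/C=C\C=O | intermediate
12 | (2E,5S,11R)-4-oxo-5,11-bis(triethylsilyloxy)dodec-2-enal | C[C@@H](O[Si](CC)(CC)CC)CCCCC[C@H](O[Si](CC)(CC)CC)C(=O)/C=C/C=O | intermediate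
13 | (2E,5S,11R)-4-oxo-5,11-bis(triethylsilyloxy)dodec-2-enoic acid | C[C@@H](O[Si](CC)(CC)CC)CCCCC[C@H](O[Si](CC)(CC)CC)C(=O)/C=C/C(=O)O | intermediate
14 | (2E,5S,11R)-5,11-dihydroxy-4-oxododec-2-enoic acid | C[C@@H](O)CCCCC[C@H](O)C(=O)/C=C/C(=O)O | intermediate
15 | mixed anhydride of 14 with 2-methyl-6-nitrobenzoic acid | C[C@@H](O)CCCCC[C@H](O)C(=O)/C=C/C(=O)OC(=O)c1c(C)cccc1[N+](=O)[O-] | intermediate
16 | (3E,6S,12R)-6-hydroxy-12-methyl-1-oxacyclododec-3-ene-2,5-dione | C[C@@H]1CCCCC[C@H](O)C(=O)/C=C/C(=O)O1 | intermediate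
17 | (3S,6S,12R)-6-hydroxy-12-methyl-3-sulfanyl-1-oxacyclododecane-2,5-dione | C[C@@H]1CCCCC[C@H](O)C(=O)C[C@H](S)C(=O)O1 | intermediate
18 | thiocladospolide F, (3S,3′S,6S,6′S,12R,12′R)-3,3′-sulfanediylbis(6-hydroxy-12-methyl-1-oxacyclododecane-2,5-dione) | C[C@@H]1CCCCC[C@H](O)C(=O)C[C@H](S[C@H]2CC(=O)[C@@H](O)CCCCC[C@@H](C)OC2=O)C(=O)O1 | target

## Step count and risks

Total steps: 7. Longest linear sequence: 7 (steps 1–7).

**Step 7** is the most likely to fail: the two C2 centres rest on substrate control, and the one-flask 2:1 stoichiometry must be clean. The fallback sets out from 16 and comes back at 17. Enone 16 is treated with thioacetic acid and 5 mol% of a cinchona-derived bifunctional squaramide (quinine or quinidine series, whichever gives 2S) in toluene at −40 °C. This gives (3S,6S,12R)-3-(acetylsulfanyl)-6-hydroxy-12-methyl-1-oxacyclododecane-2,5-dione F1. HCl in MeOH at 0 °C cleaves the thioester to thiol 17, which is now isolated and added to a second equivalent of 16 under the same catalyst to reach 18. Each C–S bond is thus made separately and under catalyst control.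

**Step 6** is the second risk: DMAP may isomerise the activated E-enoate, after which the free C5–OH would close the six-membered lactone, or C5 may epimerise. The fallback sets out from 8 and comes back at 16; it carries C5 as a robust silyl ether and C11 as a labile one.
- Ketone 8 is silylated (TESCl, imidazole) to (R)-1-(furan-2-yl)-7-(triethylsilyloxy)octan-1-one F2.
- Reduction with RuCl[(S,S)-TsDPEN](p-cymene) and HCO2Na in H2O/EtOAc gives (1S,7R)-1-(furan-2-yl)-7-(triethylsilyloxy)octan-1-ol F3.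
- TBSCl/imidazole/DMF gives (1S,7R)-1-(tert-butyldimethylsilyloxy)-1-(furan-2-yl)-7-(triethylsilyloxy)octane F4.
- Oxidation as in step 5 passes through (2Z,5S,11R)-5-(tert-butyldimethylsilyloxy)-4-oxo-11-(triethylsilyloxy)dodec-2-enal F5, (2E,5S,11R)-5-(tert-butyldimethylsilyloxy)-4-oxo-11-(triethylsilyloxy)dodec-2-enal F6 and (2E,5S,11R)-5-(tert-butyldimethylsilyloxy)-4-oxo-11-(triethylsilyloxy)dodec-2-enoic acid F7.
- Brief dilute HCl removes only the TES group to give (2E,5S,11R)-5-(tert-butyldimethylsilyloxy)-11-hydroxy-4-oxododec-2-enoic acid F8.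
- MNBA/DMAP under high dilution closes the ring through the mixed anhydride of F8 with 2-methyl-6-nitrobenzoic acid F9 to (3E,6S,12R)-6-(tert-butyldimethylsilyloxy)-12-methyl-1-oxacyclododec-3-ene-2,5-dione F10.
- HF·pyridine in THF then gives 16.

**Step 5** is the third risk: the C5 TES ether may be lost before the Z-to-E isomerisation, which would divert material to the Achmatowicz pyranone, or the isomerisation may be incomplete in the telescoped sequence. The fallback sets out from 10 and comes back at 13; it replaces halogen/chlorite oxidation by a cycloaddition that reaches the acid oxidation level directly. Furan 10 is photo-oxygenated (O2, tetraphenylporphyrin, visible light, i-Pr2NEt, CH2Cl2, −78 °C). The resulting 1-[(1S,7R)-1,7-bis(triethylsilyloxy)octyl]-2,3,7-trioxabicyclo[2.2.1]hept-5-ene F11 undergoes Kornblum–DeLaMare fragmentation to 5-hydroxy-5-[(1S,7R)-1,7-bis(triethylsilyloxy)octyl]furan-2(5H)-one F12, the ring tautomer of the Z-acid. Pyridine at rt isomerises the open form to E-acid 13, which is desilylated with dilute HCl as in step 5 to give 14.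

## Further compounds

F1 | step 7 | (3S,6S,12R)-3-(acetylsulfanyl)-6-hydroxy-12-methyl-1-oxacyclododecane-2,5-dione | C[C@@H]1CCCCC[C@H](O)C(=O)C[C@H](SC(C)=O)C(=O)O1
F2 | step 6 | (R)-1-(furan-2-yl)-7-(triethylsilyloxy)octan-1-one | C[C@@H](O[Si](CC)(CC)CC)CCCCCC(=O)c1ccco1
F3 | step 6 | (1S,7R)-1-(furan-2-yl)-7-(triethylsilyloxy)octan-1-ol | C[C@@H](O[Si](CC)(CC)CC)CCCCC[C@H](O)c1ccco1
F4 | step 6 | (1S,7R)-1-(tert-butyldimethylsilyloxy)-1-(furan-2-yl)-7-(triethylsilyloxy)octane | C[C@@H](O[Si](CC)(CC)CC)CCCCC[C@H](O[Si](C)(C)C(C)(C)C)c1ccco1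
F5 | step 6 | (2Z,5S,11R)-5-(tert-butyldimethylsilyloxy)-4-oxo-11-(triethylsilyloxy)dodec-2-enal | C[C@@H](O[Si](CC)(CC)CC)CCCCC[C@H](O[Si](C)(C)C(C)(C)C)C(=O)/C=C\C=O
F6 | step 6 | (2E,5S,11R)-5-(tert-butyldimethylsilyloxy)-4-oxo-11-(triethylsilyloxy)dodec-2-enal | C[C@@H](O[Si](CC)(CC)CC)CCCCC[C@H](O[Si](C)(C)C(C)(C)C)C(=O)/C=C/C=O
F7 | step 6 | (2E,5S,11R)-5-(tert-butyldimethylsilyloxy)-4-oxo-11-(triethylsilyloxy)dodec-2-enoic acid | C[C@@H](O[Si](CC)(CC)CC)CCCCC[C@H](O[Si](C)(C)C(C)(C)C)C(=O)/C=C/C(=O)O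
F8 | step 6 | (2E,5S,11R)-5-(tert-butyldimethylsilyloxy)-11-hydroxy-4-oxododec-2-enoic acid | C[C@@H](O)CCCCC[C@H](O[Si](C)(C)C(C)(C)C)C(=O)/C=C/C(=O)O
F9 | step 6 | mixed anhydride of F8 with 2-methyl-6-nitrobenzoic acid | C[C@@H](O)CCCCC[C@H](O[Si](C)(C)C(C)(C)C)C(=O)/C=C/C(=O)OC(=O)c1c(C)cccc1[N+](=O)[O-]
F10 | step 6 | (3E,6S,12R)-6-(tert-butyldimethylsilyloxy)-12-methyl-1-oxacyclododec-3-ene-2,5-dione | C[C@@H]1CCCCC[C@H](O[Si](C)(C)C(C)(C)C)C(=O)/C=C/C(=O)O1
F11 | step 5 | 1-[(1S,7R)-1,7-bis(triethylsilyloxy)octyl]-2,3,7-trioxabicyclo[2.2.1]hept-5-ene (bridgehead epimers) | C[C@@H](O[Si](CC)(CC)CC)CCCCC[C@H](O[Si](CC)(CC)CC)C12OC(C=C1)OO2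
F12 | step 5 | 5-hydroxy-5-[(1S,7R)-1,7-bis(triethylsilyloxy)octyl]furan-2(5H)-one (hemiketal epimers) | C[C@@H](O[Si](CC)(CC)CC)CCCCC[C@H](O[Si](CC)(CC)CC)C1(O)OC(=O)C=C1
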